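The ratio of target to other capture product is in dispute here: does it stand level in this flask, or climb?

| flask | substrate | first nucleophile | second nucleophile | capture agent | remark | time |
|---|---|---|---|---|---|---|
| Monday's | 1 mM | 1.4 mM | 2.1 mM | 0.20 mM | run made earlier |  |
| Wednesday's | 4 mM | 1.4 mM | 2.1 mM | 0.20 mM | run made earlier |  |
| flask | 2.0 mM | 1.40 mM | 2.10 mM | 0.200 mM |  | 2.5 min |

| run | time / s | target / % | other capture product / % |
|---|---|---|---|
| Monday's | 10.0 | 25.3 | 48.8 |
| Monday's | 15.0 | 25.7 | 49.7 |
| Monday's | 25.0 | 25.2 | 48.8 |
| Monday's | 50.0 | 24.9 | 49.8 |
| Monday's | 90.0 | 26.1 | 48.6 |
| Wednesday's | 10.0 | 23.2 | 39.5 |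
| Wednesday's | 15.0 | 23.8 | 39.1 |
| Wednesday's | 25.0 | 24.1 | 39.2 |
| Wednesday's | 50.0 | 23.7 | 39.5 |
| Wednesday's | 90.0 | 24.2 | 39.0 |

(scatter of a reading: 0.5 percentage points)

1. ratio of target to other capture product at 0.15 s
2. ratio of target to other capture product at 2.5 min

- the earlier runs were read with a standard deviation of 0.5 percentage points
- a reading or a percentage of target counts all its forms, free or not

Monday's means are 25.4% target and 49.1% other capture product, a ratio of 0.518. Wednesday's ratio reads 0.606.

The first chemist points to columns that stand level from 10.0 s to 90.0 s. For her the ratio does not move in time, so interpolating on the substrate charge puts this flask at 0.547 at both asked times.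

The second chemist answers that the level columns begin at 10.0 s, later than the early time asked. Suppose one short-lived species feeds both captures, and let B and D be the free first and second nucleophile. Dividing one rate of formation by the other drops time out: target per other capture product, at any moment, is S·B/D, with S the ratio of the two capture constants. Summed over a run, S is the logarithm of charge over remainder for the first nucleophile, divided by the same logarithm for the second. This selectivity factor reads 0.752 on Monday's means.

At 0.15 s, far earlier than the first reading, she takes B and D near their charges. My own reckoning on that view gives S times charge over charge, 0.502, below the first chemist's figure.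

The forecast takes the second side with 0.485 early, a little under my figure, and 0.54 late: “Early ratio: 0.65 × 1.4/1.9 ≈ 0.48, assuming this binding is already established.”

The flask gives 0.490 at 0.15 s and 0.549 at 2.5 min, so the ratio climbs and the forecast stands.

    substrate → open intermediate (k = 0.735 s⁻¹)
    first nucleophile + open intermediate → target (k = 762 M⁻¹ s⁻¹)
    second nucleophile + open intermediate → other capture product (k = 1040 M⁻¹ s⁻¹)
    open intermediate → solvolysis product (k = 0.990 s⁻¹)
    second nucleophile + target ⇌ idle adduct, settled at all times (K = 325 M⁻¹)
    open intermediate + capture agent → trapped intermediate (k = 5.13 M⁻¹ s⁻¹)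

The first chemist keeps the later stretch: at 0.250 min this flask has 0% substrate and a ratio of 0.549, and a run ten times as long changes nothing. The same S on this flask gave 0.502 against 0.490. In a neighbour flask charged with 3.5 mM of first nucleophile, S times the charges gives 1.25 at 0.15 s; that neighbour flask gives 1.23 there and 1.40 at 2.5 min, ending with 46.6% target, all forms counted, against 33.3% other capture product.

(The readings stem from a simulated flask for an exercise; noise was put on by code.)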